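Ring A of the isoflavan is taken apart at C4a–C5 and C8–C8a. A Stille coupling of racemic 4-chloro-2,3-dimethoxycyclobutenone with an (S)-3-aryl-5-stannyl-3,4-dihydro-2H-pyran, followed by ring opening to a dienylketene and 6π closure, should build ring A in one operation. The step exploits the oxygenation of ring A: O1 on C8a comes from the enol ether, the methoxy groups on C6 and C7 from the squarate, and the ketene carbon becomes C8, the only free phenol. The stannane already holds O1, C2, C3 (the sole stereocentre, set by an oxazolidinone-directed propargylation) and C4, with ring B masked as a hydroquinone dibenzyl ether.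

Key step: step 13

Assumption: 2,3-dimethoxy-1,4-benzoquinone 1 is taken as a purchasable compound; it is also the product of a single (NH4)2Ce(NO3)6 oxidation of 1,2,3,4-tetramethoxybenzene.

Step 1
Reactants: 1 2,3-dimethoxy-1,4-benzoquinone
Product: 3 1,4-bis(benzyloxy)-2,3-dimethoxybenzene, via 2,3-dimethoxybenzene-1,4-diol 2 (not isolated)
Conditions: Na2S2O4, EtOAc/H2O, rt; then BnBr, K2CO3, degassed DMF, 60 °C
Reagents that add atoms: benzyl bromide, BrCc1ccccc1
Why: Dithionite reduction of the quinone followed by double Williamson etherification of the hydroquinone should give the dibenzyl ether, exclusion of air keeping the electron-rich diol from reoxidising.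

Step 2
Reactants: 3 1,4-bis(benzyloxy)-2,3-dimethoxybenzene
Product: 4 1,4-bis(benzyloxy)-5-bromo-2,3-dimethoxybenzene
Conditions: NBS (1.0 equiv), MeCN, 0 °C to rt
Reagents that add atoms: N-bromosuccinimide, O=C1CCC(=O)N1Br
Why: Electrophilic aromatic bromination; the two free ring positions are equivalent and each lies ortho and para to an oxygen, so one equivalent should give a single monobromide.

Step 3
Reactants: 4 1,4-bis(benzyloxy)-5-bromo-2,3-dimethoxybenzene; 5 (2-tert-butoxy-2-oxoethyl)zinc chloride (THF or ether solution)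
Product: 6 tert-butyl 2-[2,5-bis(benzyloxy)-3,4-dimethoxyphenyl]acetate
Conditions: Pd2(dba)3 (2.5 mol %), XPhos (10 mol %), THF, 65 °C
Reagents that add atoms: none
Why: Palladium-catalysed α-arylation of an ester through its zinc enolate (Reformatsky–Negishi coupling) runs under neutral conditions, and the bulky electron-rich phosphine allows oxidative addition to the electron-rich, ortho-substituted bromide.

Step 4
Reactants: 6 tert-butyl 2-[2,5-bis(benzyloxy)-3,4-dimethoxyphenyl]acetate
Product: 7 2-[2,5-bis(benzyloxy)-3,4-dimethoxyphenyl]acetic acid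
Conditions: TFA/CH2Cl2 (1:4), 0 °C to rt
Reagents that add atoms: none
Why: Acidolysis of the tert-butyl ester by alkyl–oxygen cleavage (loss of isobutene) should leave the aryl benzyl ethers intact in dilute acid at or below room temperature.

Step 5
Reactants: 7 2-[2,5-bis(benzyloxy)-3,4-dimethoxyphenyl]acetic acid; 8 (4S)-4-benzyl-1,3-oxazolidin-2-one
Product: 10 (4S)-4-benzyl-3-{2-[2,5-bis(benzyloxy)-3,4-dimethoxyphenyl]acetyl}-1,3-oxazolidin-2-one, via mixed pivalic anhydride 9 (not isolated)
Conditions: PivCl, Et3N, THF, −20 °C; then 8, LiCl, −20 °C to rt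
Reagents that add atoms: none
Why: Mixed-anhydride N-acylation of the oxazolidinone, in which LiCl/Et3N activates the carbamate and attack goes to the less hindered arylacetyl carbonyl.

Step 6
Reactants: 10 (4S)-4-benzyl-3-{2-[2,5-bis(benzyloxy)-3,4-dimethoxyphenyl]acetyl}-1,3-oxazolidin-2-one; 11 propargyl bromide
Product: 13 (4S)-4-benzyl-3-{(2S)-2-[2,5-bis(benzyloxy)-3,4-dimethoxyphenyl]pent-4-ynoyl}-1,3-oxazolidin-2-one, via sodium Z-enolate 12 (not isolated)
Conditions: NaN(SiMe3)2, THF, −78 °C; then propargyl bromide, −78 to −40 °C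
Reagents that add atoms: none
Why: Evans asymmetric alkylation: the sodium-chelated Z-enolate is attacked by the propargyl halide on the face away from the C4 benzyl group of the auxiliary, which should set the future C3 as (S) (priorities C=O > aryl > propargyl).

Step 7
Reactants: 13 (4S)-4-benzyl-3-{(2S)-2-[2,5-bis(benzyloxy)-3,4-dimethoxyphenyl]pent-4-ynoyl}-1,3-oxazolidin-2-one
Product: 14 (2S)-2-[2,5-bis(benzyloxy)-3,4-dimethoxyphenyl]pent-4-yn-1-ol
Conditions: LiBH4, H2O (1 equiv), Et2O, 0 °C
Reagents that add atoms: none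
Why: Reductive cleavage of the imide at the exocyclic carbonyl gives the primary alcohol and returns the auxiliary; the alkyne is inert to borohydride and the non-basic conditions should not enolise the α-aryl stereocentre.

Step 8
Reactants: 14 (2S)-2-[2,5-bis(benzyloxy)-3,4-dimethoxyphenyl]pent-4-yn-1-ol
Product: 15 (3S)-3-[2,5-bis(benzyloxy)-3,4-dimethoxyphenyl]-3,4-dihydro-2H-pyran
Conditions: W(CO)6 (25 mol %), Et3N, THF, hν (350 nm), 60 °C
Reagents that add atoms: none
Why: Tungsten-vinylidene endo-cycloisomerisation of a pent-4-yn-1-ol: photogenerated W(CO)5 converts the terminal alkyne into a vinylidene whose electrophilic carbon is attacked by the hydroxyl, and protonolysis releases the six-membered enol ether without touching C3.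

Step 9
Reactants: 15 (3S)-3-[2,5-bis(benzyloxy)-3,4-dimethoxyphenyl]-3,4-dihydro-2H-pyran
Product: 17 (3S)-3-[2,5-bis(benzyloxy)-3,4-dimethoxyphenyl]-5-bromo-3,4-dihydro-2H-pyran, via trans-dibromide 16 (not isolated)
Conditions: Br2 (1.0 equiv), CH2Cl2, −78 °C; then Et3N, −78 °C to rt
Reagents that add atoms: bromine, BrBr
Why: Bromination–dehydrobromination of an enol ether: bromine adds to the enol ether far faster than it substitutes ring B at −78 °C, and amine-induced loss of HBr through the oxocarbenium ion restores the double bond with bromine on C5.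

Step 10
Reactants: 17 (3S)-3-[2,5-bis(benzyloxy)-3,4-dimethoxyphenyl]-5-bromo-3,4-dihydro-2H-pyran
Product: 18 tributyl{(3S)-3-[2,5-bis(benzyloxy)-3,4-dimethoxyphenyl]-3,4-dihydro-2H-pyran-5-yl}stannane
Conditions: Bu3SnSnBu3 (2 equiv), Pd(PPh3)4 (5 mol %), toluene, 100 °C; chromatography on Et3N-deactivated silica
Reagents that add atoms: hexabutylditin, CCCC[Sn](CCCC)(CCCC)[Sn](CCCC)(CCCC)CCCC
Why: Palladium-catalysed stannylation of an alkenyl bromide with a distannane is preferred to bromine–lithium exchange because the alkenyllithium would carry lithium anti to the ring C–O bond and could fragment to an alkynolate; the acid-labile β-stannyl enol ether is kept on base-treated silica.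

Step 11
Reactants: 19 dimethyl squarate
Product: 20 rac-4-hydroxy-2,3-dimethoxycyclobut-2-en-1-one
Conditions: LiAlH(Ot-Bu)3 (1.05 equiv), THF, −78 °C; pH 7 buffer work-up
Reagents that add atoms: none
Why: Chemoselective 1,2-reduction of one squarate carbonyl by a bulky, mild hydride; the alkoxide formed should deactivate the remaining vinylogous ester towards a second reduction.

Step 12
Reactants: 20 rac-4-hydroxy-2,3-dimethoxycyclobut-2-en-1-one
Product: 22 rac-4-chloro-2,3-dimethoxycyclobut-2-en-1-one, via chlorosulfite 21 (not isolated)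
Conditions: SOCl2 (1.1 equiv), pyridine (1.2 equiv), CH2Cl2, −20 to 0 °C; used at once
Reagents that add atoms: thionyl chloride, O=S(Cl)Cl
Why: Chlorodehydroxylation of an α-hydroxy ketone through its chlorosulfite, as in the conversion of acyloins into α-chloro ketones; pyridine traps the HCl that could otherwise strip a methyl group from the vinylogous ester.

Step 13
Reactants: 18 tributyl{(3S)-3-[2,5-bis(benzyloxy)-3,4-dimethoxyphenyl]-3,4-dihydro-2H-pyran-5-yl}stannane; 22 rac-4-chloro-2,3-dimethoxycyclobut-2-en-1-one (1.2 equiv)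
Product: 26 (3S)-3-[2,5-bis(benzyloxy)-3,4-dimethoxyphenyl]-6,7-dimethoxy-3,4-dihydro-2H-chromen-8-ol, via alkenylcyclobutenone 23 (not isolated), via dienylketene 24 (not isolated), via cyclohexadienone 25 (not isolated)
Conditions: PdCl2(PhCN)2 (5 mol %), tri(2-furyl)phosphine (10 mol %), dioxane, 50 °C then 100 °C
Reagents that add atoms: none
Why: Zerovalent palladium inserts into the allylic, α-keto C–Cl bond of 22, the dihydropyranyl group passes from tin to palladium, and reductive elimination at the CH terminus joins C4a to C5 in 23. On warming, 23 opens reversibly by a conrotatory 4π process, and only isomer 24, in which the ketene arm lies cis to the dihydropyranyl group, can close. Ring A closes by a thermal disrotatory 6π electrocyclisation in which the ketene carbon (C8) bonds to the enol ether carbon C8a, and enolisation of 25 gives the phenol, so the former carbonyl oxygen becomes the free C8 hydroxyl. The closest known reaction type is the palladium/tri(2-furyl)phosphine coupling of 4-chlorocyclobutenones with alkenylstannanes with in situ benzannulation to phenols. No lasting stereocentre is created (C4 of 23 and C8a of 25 both end up sp2), and C3 is remote from every reacting atom and should not epimerise under these neutral conditions. The selectivity needed is coupling at C4 and not at the methoxy-bearing allyl terminus C2, which the smaller CH terminus and the retained vinylogous ester conjugation should secure; the ring A pattern then follows from connectivity, the chloride carbon becoming C5 and the carbonyl carbon C8.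

Step 14
Reactants: 26 (3S)-3-[2,5-bis(benzyloxy)-3,4-dimethoxyphenyl]-6,7-dimethoxy-3,4-dihydro-2H-chromen-8-ol
Product: 28 2-[(3S)-8-hydroxy-6,7-dimethoxy-3,4-dihydro-2H-chromen-3-yl]-5,6-dimethoxycyclohexa-2,5-diene-1,4-dione, via hydroquinone 27 (not isolated)
Conditions: H2 (1 atm), 10% Pd/C, EtOAc, rt; filter under argon; then Ag2O, Na2SO4, Et2O, rt
Reagents that add atoms: none
Why: Hydrogenolysis of the two benzyl ethers followed by two-electron oxidation of the ring B hydroquinone with Ag2O; the single phenol of ring A is much harder to oxidise and should remain, and C3 is not affected.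

Compound list
1 | 2,3-dimethoxy-1,4-benzoquinone | COC1=C(OC)C(=O)C=CC1=O | starting material
2 | 2,3-dimethoxybenzene-1,4-diol | COc1c(O)ccc(O)c1OC | intermediate
3 | 1,4-bis(benzyloxy)-2,3-dimethoxybenzene | COc1c(OC)c(OCc4ccccc4)ccc1OCc5ccccc5 | intermediate
4 | 1,4-bis(benzyloxy)-5-bromo-2,3-dimethoxybenzene | COc1c(OC)c(OCc4ccccc4)cc(Br)c1OCc5ccccc5 | intermediate
5 | (2-tert-butoxy-2-oxoethyl)zinc chloride | CC(C)(C)OC(=O)C[Zn]Cl | starting material
6 | tert-butyl 2-[2,5-bis(benzyloxy)-3,4-dimethoxyphenyl]acetate | COc1c(OC)c(OCc4ccccc4)cc(CC(=O)OC(C)(C)C)c1OCc5ccccc5 | intermediate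
7 | 2-[2,5-bis(benzyloxy)-3,4-dimethoxyphenyl]acetic acid | COc1c(OC)c(OCc4ccccc4)cc(CC(=O)O)c1OCc5ccccc5 | intermediate
8 | (4S)-4-benzyl-1,3-oxazolidin-2-one | O=C1OC[C@H](Cc2ccccc2)N1 | starting material
9 | 2-[2,5-bis(benzyloxy)-3,4-dimethoxyphenyl]acetic pivalic anhydride | COc1c(OC)c(OCc4ccccc4)cc(CC(=O)OC(=O)C(C)(C)C)c1OCc5ccccc5 | intermediate
10 | (4S)-4-benzyl-3-{2-[2,5-bis(benzyloxy)-3,4-dimethoxyphenyl]acetyl}-1,3-oxazolidin-2-one | COc1c(OC)c(OCc4ccccc4)cc(CC(=O)N2[C@@H](Cc3ccccc3)COC2=O)c1OCc5ccccc5 | intermediate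
11 | propargyl bromide (3-bromoprop-1-yne) | C#CCBr | starting material
12 | sodium (Z)-enolate of 10 (aryl cis to the enolate oxygen) | COc1c(OC)c(OCc4ccccc4)cc(/C=C(\[O-])N2[C@@H](Cc3ccccc3)COC2=O)c1OCc5ccccc5.[Na+] | intermediate
13 | (4S)-4-benzyl-3-{(2S)-2-[2,5-bis(benzyloxy)-3,4-dimethoxyphenyl]pent-4-ynoyl}-1,3-oxazolidin-2-one | COc1c(OC)c(OCc4ccccc4)cc([C@H](CC#C)C(=O)N2[C@@H](Cc3ccccc3)COC2=O)c1OCc5ccccc5 | intermediate
14 | (2S)-2-[2,5-bis(benzyloxy)-3,4-dimethoxyphenyl]pent-4-yn-1-ol | COc1c(OC)c(OCc4ccccc4)cc([C@H](CC#C)CO)c1OCc5ccccc5 | intermediate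
15 | (3S)-3-[2,5-bis(benzyloxy)-3,4-dimethoxyphenyl]-3,4-dihydro-2H-pyran | COc1c(OC)c(OCc4ccccc4)cc([C@H]2COC=CC2)c1OCc5ccccc5 | intermediate
16 | (5S)-5-[2,5-bis(benzyloxy)-3,4-dimethoxyphenyl]-2,3-dibromooxane (2,3-trans, both trans pairs) | COc1c(OC)c(OCc4ccccc4)cc([C@H]2COC(Br)C(Br)C2)c1OCc5ccccc5 | intermediate
17 | (3S)-3-[2,5-bis(benzyloxy)-3,4-dimethoxyphenyl]-5-bromo-3,4-dihydro-2H-pyran | COc1c(OC)c(OCc4ccccc4)cc([C@H]2COC=C(Br)C2)c1OCc5ccccc5 | intermediate
18 | tributyl{(3S)-3-[2,5-bis(benzyloxy)-3,4-dimethoxyphenyl]-3,4-dihydro-2H-pyran-5-yl}stannane | COc1c(OC)c(OCc4ccccc4)cc([C@H]2COC=C([Sn](CCCC)(CCCC)CCCC)C2)c1OCc5ccccc5 | intermediate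
19 | dimethyl squarate (3,4-dimethoxycyclobut-3-ene-1,2-dione) | COC1=C(OC)C(=O)C1=O | starting material
20 | rac-4-hydroxy-2,3-dimethoxycyclobut-2-en-1-one | COC1=C(OC)C(O)C1=O | intermediate
21 | rac-2,3-dimethoxy-4-oxocyclobut-2-en-1-yl chlorosulfite | COC1=C(OC)C(OS(Cl)=O)C1=O | intermediate
22 | rac-4-chloro-2,3-dimethoxycyclobut-2-en-1-one | COC1=C(OC)C(Cl)C1=O | intermediate
23 | 4-{(3S)-3-[2,5-bis(benzyloxy)-3,4-dimethoxyphenyl]-3,4-dihydro-2H-pyran-5-yl}-2,3-dimethoxycyclobut-2-en-1-one (both C4 epimers) | COc1c(OC)c(OCc4ccccc4)cc([C@H]2COC=C(C3C(OC)=C(OC)C3=O)C2)c1OCc5ccccc5 | intermediate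
24 | (3E)-4-{(3S)-3-[2,5-bis(benzyloxy)-3,4-dimethoxyphenyl]-3,4-dihydro-2H-pyran-5-yl}-2,3-dimethoxybuta-1,3-dien-1-one (ketene arm cis to the pyranyl group) | COc1c(OC)c(OCc4ccccc4)cc([C@H]2COC=C(/C=C(OC)\C(OC)=C=O)C2)c1OCc5ccccc5 | intermediate
25 | (3S)-3-[2,5-bis(benzyloxy)-3,4-dimethoxyphenyl]-6,7-dimethoxy-3,4-dihydro-2H-chromen-8(8aH)-one (both C8a epimers) | COc1c(OC)c(OCc4ccccc4)cc([C@H]2COC3C(=O)C(OC)=C(OC)C=C3C2)c1OCc5ccccc5 | intermediate
26 | (3S)-3-[2,5-bis(benzyloxy)-3,4-dimethoxyphenyl]-6,7-dimethoxy-3,4-dihydro-2H-chromen-8-ol | COc1c(OC)c(OCc4ccccc4)cc([C@H]2COc3c(cc(OC)c(OC)c3O)C2)c1OCc5ccccc5 | intermediate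
27 | 2-[(3S)-8-hydroxy-6,7-dimethoxy-3,4-dihydro-2H-chromen-3-yl]-5,6-dimethoxybenzene-1,4-diol | COc1c(OC)c(O)cc([C@H]2COc3c(cc(OC)c(OC)c3O)C2)c1O | intermediate
28 | 2-[(3S)-8-hydroxy-6,7-dimethoxy-3,4-dihydro-2H-chromen-3-yl]-5,6-dimethoxycyclohexa-2,5-diene-1,4-dione | COC1=C(OC)C(=O)C([C@H]2COc3c(cc(OC)c(OC)c3O)C2)=CC1=O | target

Total step count: 14. Longest linear sequence: 12 steps (steps 1 to 10, then 13 and 14); steps 11 and 12 form the short second branch.

Steps most likely to fail

1. Step 13. Transfer of the hindered dihydropyranyl group from tin to palladium may be slower than loss of tin by protonation at the enol ether carbon (the phenol being formed is a proton source), so that the coupling stalls while the chloride decays. Fallback: setting out from bromide 17 and chloride 22, Miyaura borylation of 17 (bis(pinacolato)diboron, PdCl2(PPh3)2, PPh3, KOPh, toluene, 50 °C) should give the pinacol boronate F1, which is less prone to protonolysis. Suzuki–Miyaura coupling of F1 with the allylic chloride 22 (PdCl2(PhCN)2, tri(2-furyl)phosphine, anhydrous CsF, dioxane, 50 °C), followed by heating to 100 °C, should pass through 23 and rejoin the route at 26.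

2. Step 12. Ionisation at C4 during chlorination or storage, followed by loss of a methyl group from the methoxy-stabilised cation, would collapse the ring to a cyclobutenedione. Fallback: setting out from alcohol 20, acetylation (Ac2O, pyridine, DMAP, CH2Cl2, 0 °C) should give the storable allylic ester rac-2,3-dimethoxy-4-oxocyclobut-2-en-1-yl acetate F2. Zerovalent palladium can ionise F2 to the same oxocyclobutenyl palladium species, so an allylic Stille coupling of F2 with stannane 18 (Pd2(dba)3, tri(2-furyl)phosphine, LiCl, DMF, 50 °C then 100 °C) should lead through 23 to 26, where the route is rejoined.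

3. Step 10. Oxidative addition to the electron-rich alkenyl bromide may be slow, and the stannane formed may couple with bromide still present (dimerisation). Fallback: setting out from bromide 17, bromine–lithium exchange (t-BuLi, 2 equiv, THF/Et2O/pentane, −100 °C) should give the alkenyllithium F3, which is quenched within minutes with Bu3SnCl to return to stannane 18. The very low temperature and short lifetime are meant to outrun ring opening of the lithium species.

Further compounds
F1 | step 13 | 2-{(3S)-3-[2,5-bis(benzyloxy)-3,4-dimethoxyphenyl]-3,4-dihydro-2H-pyran-5-yl}-4,4,5,5-tetramethyl-1,3,2-dioxaborolane | COc1c(OC)c(OCc4ccccc4)cc([C@H]2COC=C(B3OC(C)(C)C(C)(C)O3)C2)c1OCc5ccccc5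
F2 | step 12 | rac-2,3-dimethoxy-4-oxocyclobut-2-en-1-yl acetate | COC1=C(OC)C(OC(C)=O)C1=O
F3 | step 10 | {(3S)-3-[2,5-bis(benzyloxy)-3,4-dimethoxyphenyl]-3,4-dihydro-2H-pyran-5-yl}lithium | COc1c(OC)c(OCc4ccccc4)cc([C@H]2COC=C([Li])C2)c1OCc5ccccc5
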